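## Retrosynthetic overview

1. Target 17 comes from flavone 16 by one acid step that removes three MOM groups (5-OH, 7-OH, 4'-OH).
2. Key step: ring C, the only ring formed, is closed last from iodophenol 5, CO and arylacetylene 13. A Pd-catalysed carbonylative Sonogashira coupling with amine-relayed 6-endo annulation makes C4a–C4, C4–C3 and O1–C2, replacing the usual Baker–Venkataraman or chalcone route from an acetophenone.
3. 5 comes from ortho-iodination of the C2v-symmetric phenol 4, which comes from sterically controlled Ir C–H borylation/oxidation of bis-MOM 2-methoxyresorcinol 2. The symmetry removes the 6-OMe/8-OMe ambiguity.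
4. 13 comes from Sonogashira coupling of 10, which comes from desymmetrising mono I/Mg exchange, borylation and oxidation of 1,4-diiodo-2,5-dimethoxybenzene 6.
5. Rings A and B are bought as symmetric arenes and functionalised in parallel; ring C follows.

Assumption: the target is 5,7,4'-trihydroxy-6,2',5'-trimethoxyflavone, C18H16O8. Its SMILES has no stereocentre and no stereoaxis, so it is achiral and "single enantiomer" needs no stereocontrol.

## Route

Step 1
Reactants: 1 2-methoxyresorcinol (2-methoxybenzene-1,3-diol)
Product: 2 2-methoxy-1,3-bis(methoxymethoxy)benzene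
Conditions: MOMCl (2.5 equiv), iPr2NEt (3 equiv), CH2Cl2, 0 °C to rt
Reagents that add atoms: chloromethyl methyl ether (MOMCl), COCCl
Why: O-alkylation of both phenols (MOM acetal protection) gives a group that tolerates base, Ir and Pd, has no arene C–H bond that step 2 could borylate, and leaves in one acid step at the end; no stereocentre is formed.

Step 2
Reactants: 2 2-methoxy-1,3-bis(methoxymethoxy)benzene
Product: 4 4-methoxy-3,5-bis(methoxymethoxy)phenol, via aryl pinacol boronate 3 (not isolated)
Conditions: [Ir(OMe)(cod)]2 (1.5 mol %), dtbpy (3 mol %), B2pin2 (0.6 equiv, both boron atoms used), THF, 80 °C; then aq NaOH, 30% H2O2, 0 °C to rt; work-up at pH 6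
Reagents that add atoms: bis(pinacolato)diboron, CC1(C)OB(OC1(C)C)B1OC(C)(C)C(C)(C)O1 (Bpin group of 3 only); hydrogen peroxide, OO (the new phenol oxygen)
Why: Sterically controlled Ir-catalysed aromatic C–H borylation (Hartwig–Miyaura type) attacks only C5, the one C–H with no ortho substituent and a site electrophilic substitution cannot reach, and peroxide ipso-hydroxylation (1,2-aryl shift from B to O) then gives the phenol in the same flask; no stereocentre.

Step 3
Reactants: 4 4-methoxy-3,5-bis(methoxymethoxy)phenol
Product: 5 2-iodo-4-methoxy-3,5-bis(methoxymethoxy)phenol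
Conditions: NIS (1.0 equiv), MeCN, −20 °C to 0 °C, dark; store 5 cold and dark
Reagents that add atoms: N-iodosuccinimide, O=C1CCC(=O)N1I
Why: Electrophilic aromatic iodination ortho to the free OH can give only one mono-iodide because the two open positions of symmetric 4 are equivalent, which fixes the later 6-OMe/8-H pattern, while acid-free NIS at low temperature spares the MOM acetals and limits di-iodination.

Step 4
Reactants: 6 1,4-diiodo-2,5-dimethoxybenzene
Product: 9 4-iodo-2,5-dimethoxyphenol, via arylmagnesium chloride 7 (not isolated), via dimethyl arylboronate 8 (not isolated)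
Conditions: iPrMgCl·LiCl (1.05 equiv), THF, −20 °C to 0 °C; B(OMe)3 (1.5 equiv), −20 °C to rt; then aq NaOH, 30% H2O2, 0 °C to rt; work-up at pH 5
Reagents that add atoms: isopropylmagnesium chloride–lithium chloride, CC(C)[Mg]Cl.[Li+].[Cl-] (MgCl of 7 only); trimethyl borate, COB(OC)OC (B(OMe)2 of 8 only); hydrogen peroxide, OO (the new phenol oxygen)
Why: Desymmetrising mono iodine–magnesium exchange (turbo-Grignard) stops after one exchange because the aryl-Mg ring is too electron-rich for a second, and borate trapping with peroxide ipso-hydroxylation turns that carbon into the phenol; the two iodines are equivalent, so one regioisomer results.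

Step 5
Reactants: 9 4-iodo-2,5-dimethoxyphenol
Product: 10 1-iodo-2,5-dimethoxy-4-(methoxymethoxy)benzene
Conditions: MOMCl (1.3 equiv), iPr2NEt (1.6 equiv), CH2Cl2, 0 °C to rt
Reagents that add atoms: chloromethyl methyl ether (MOMCl), COCCl
Why: MOM protection by O-alkylation masks the phenol, which would otherwise give an unstable 4-ethynylphenol and would compete as an O-nucleophile for the acyl-palladium species in step 7.

Step 6
Reactants: 10 1-iodo-2,5-dimethoxy-4-(methoxymethoxy)benzene; 11 trimethylsilylacetylene
Product: 13 1-ethynyl-2,5-dimethoxy-4-(methoxymethoxy)benzene, via TMS-alkyne 12 (not isolated)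
Conditions: PdCl2(PPh3)2 (2 mol %), CuI (4 mol %), 11 (1.3 equiv), Et3N–THF, rt to 40 °C; filter off the ammonium salt, concentrate; K2CO3 (0.2 equiv), MeOH, rt
Reagents that add atoms: trimethylsilylacetylene (compound 11), C#C[Si](C)(C)C
Why: Sonogashira coupling of an aryl iodide runs under mild conditions even on this electron-rich ring, and carbonate-catalysed methanolysis of the C–Si bond (protodesilylation) frees the terminal alkyne without touching the MOM or methyl ethers.

Step 7
Reactants: 5 2-iodo-4-methoxy-3,5-bis(methoxymethoxy)phenol; 13 1-ethynyl-2,5-dimethoxy-4-(methoxymethoxy)benzene (1.3 equiv)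
Product: 16 2-[2,5-dimethoxy-4-(methoxymethoxy)phenyl]-6-methoxy-5,7-bis(methoxymethoxy)-4H-chromen-4-one, via ynone 14 (not isolated), via enaminone 15 (not isolated)
Conditions: PdCl2(dppf) (5 mol %), CO (20 bar), Et2NH (solvent and base), no Cu, 100 °C, autoclave
Reagents that add atoms: carbon monoxide, [C-]#[O+] (becomes C4=O); diethylamine, CCNCC (NEt2 group of 15 only)
Why: In this carbonylative Sonogashira coupling/annulation, oxidative addition of the C–I bond, fast CO insertion into the electron-rich aryl–Pd bond and alkynylation give ynone 14, Et2NH adds in conjugate fashion to give enaminone 15, and the ortho-OH displaces the amine at the β-carbon (oxa-Michael addition–elimination), so only the 6-endo flavone forms and not the 5-exo aurone; high CO pressure and the absence of copper suppress direct coupling to a benzofuran, and no stereocentre is formed.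

Step 8
Reactants: 16 2-[2,5-dimethoxy-4-(methoxymethoxy)phenyl]-6-methoxy-5,7-bis(methoxymethoxy)-4H-chromen-4-one
Product: 17 5,7-dihydroxy-2-(4-hydroxy-2,5-dimethoxyphenyl)-6-methoxy-4H-chromen-4-one (target)
Conditions: HCl (1.25 M in MeOH), 50 °C, 2 h
Reagents that add atoms: none
Why: Acid-catalysed acetal exchange (MOM cleavage) frees all three phenols at once, while the aryl methyl ethers are inert and the conditions are far too mild for Wessely–Moser ring-opening isomerisation to the 8-methoxy isomer.

## Compound list

1 | 2-methoxyresorcinol | COc1c(O)cccc1O | starting material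
2 | 2-methoxy-1,3-bis(methoxymethoxy)benzene | COCOc1cccc(OCOC)c1OC | intermediate
3 | 2-[4-methoxy-3,5-bis(methoxymethoxy)phenyl]-4,4,5,5-tetramethyl-1,3,2-dioxaborolane (formed in the flask, step 2) | COCOc1cc(B2OC(C)(C)C(C)(C)O2)cc(OCOC)c1OC | intermediate
4 | 4-methoxy-3,5-bis(methoxymethoxy)phenol | COCOc1cc(O)cc(OCOC)c1OC | intermediate
5 | 2-iodo-4-methoxy-3,5-bis(methoxymethoxy)phenol | COCOc1cc(O)c(I)c(OCOC)c1OC | intermediate
6 | 1,4-diiodo-2,5-dimethoxybenzene | COc1cc(I)c(OC)cc1I | starting material
7 | (4-iodo-2,5-dimethoxyphenyl)magnesium chloride (formed in the flask, step 4) | COc1cc([Mg]Cl)c(OC)cc1I | intermediate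
8 | dimethyl (4-iodo-2,5-dimethoxyphenyl)boronate (formed in the flask, step 4; present as its methoxide ate complex) | COB(OC)c1cc(OC)c(I)cc1OC | intermediate
9 | 4-iodo-2,5-dimethoxyphenol | COc1cc(I)c(OC)cc1O | intermediate
10 | 1-iodo-2,5-dimethoxy-4-(methoxymethoxy)benzene | COCOc1cc(OC)c(I)cc1OC | intermediate
11 | trimethylsilylacetylene | C#C[Si](C)(C)C | starting material
12 | {[2,5-dimethoxy-4-(methoxymethoxy)phenyl]ethynyl}trimethylsilane (formed in the flask, step 6) | COCOc1cc(OC)c(C#C[Si](C)(C)C)cc1OC | intermediate
13 | 1-ethynyl-2,5-dimethoxy-4-(methoxymethoxy)benzene | COCOc1cc(OC)c(C#C)cc1OC | intermediate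
14 | 3-[2,5-dimethoxy-4-(methoxymethoxy)phenyl]-1-[2-hydroxy-5-methoxy-4,6-bis(methoxymethoxy)phenyl]prop-2-yn-1-one (formed in the flask, step 7) | COCOc1cc(O)c(C(=O)C#Cc2cc(OC)c(OCOC)cc2OC)c(OCOC)c1OC | intermediate
15 | 3-(diethylamino)-3-[2,5-dimethoxy-4-(methoxymethoxy)phenyl]-1-[2-hydroxy-5-methoxy-4,6-bis(methoxymethoxy)phenyl]prop-2-en-1-one (formed in the flask, step 7; E/Z mixture, geometry without consequence) | COCOc1cc(O)c(C(=O)C=C(N(CC)CC)c2cc(OC)c(OCOC)cc2OC)c(OCOC)c1OC | intermediate
16 | 2-[2,5-dimethoxy-4-(methoxymethoxy)phenyl]-6-methoxy-5,7-bis(methoxymethoxy)-4H-chromen-4-one | COCOc1cc2oc(-c3cc(OC)c(OCOC)cc3OC)cc(=O)c2c(OCOC)c1OC | intermediate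
17 | 5,7-dihydroxy-2-(4-hydroxy-2,5-dimethoxyphenyl)-6-methoxy-4H-chromen-4-one (achiral) | COc1cc(-c2cc(=O)c3c(O)c(OC)c(O)cc3o2)c(OC)cc1O | target

## Step count and risks

Total step count: 8.
Longest linear sequence: 5 steps. Both branches are this long: steps 4, 5, 6, 7, 8 and steps 1, 2, 3, 7, 8.

**Step 7 (highest risk).** The aryl iodide is very electron-rich and flanked by two oxygen substituents. Direct coupling to a 2-arylbenzofuran, aminocarbonylation to the diethylamide, or loss of iodine may compete with ynone formation.

The fallback sets out from 4 and 13 and comes back to the route at 14, and from there at 16. It replaces CO insertion by carbonyl addition and makes step 3 unnecessary. Magnesium-mediated ortho-formylation of 4 (MgCl2, Et3N, paraformaldehyde, MeCN, reflux) gives 2-hydroxy-5-methoxy-4,6-bis(methoxymethoxy)benzaldehyde F1. Again only one regioisomer is possible. Alkyne 13 is deprotonated with n-BuLi (THF, −78 °C) to lithium [2,5-dimethoxy-4-(methoxymethoxy)phenyl]acetylide F2. Of the 2.2 equiv used, the first is spent on the phenol and recovered as 13. Addition to F1 gives racemic 3-[2,5-dimethoxy-4-(methoxymethoxy)phenyl]-1-[2-hydroxy-5-methoxy-4,6-bis(methoxymethoxy)phenyl]prop-2-yn-1-ol F3. MnO2 (CH2Cl2, rt) oxidises this benzylic propargylic alcohol to ynone 14, which erases its stereocentre. Et2NH (EtOH, 60 °C) then closes 14 by way of 15 to 16.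

**Step 3.** Phenol 4 is a highly activated 4-methoxyphenol. Di-iodination or oxidation to a quinone may erode the yield.

The fallback sets out from 4 and comes back at 5. It uses directed ortho-metalation, so exactly one iodine is delivered and no oxidant meets a free phenol. Treating 4 with ClC(O)NEt2 and K2CO3 (MeCN, reflux) gives 4-methoxy-3,5-bis(methoxymethoxy)phenyl N,N-diethylcarbamate F4. s-BuLi/TMEDA (THF, −78 °C) removes the proton between the carbamate and the OMOM group to give 2-lithio-4-methoxy-3,5-bis(methoxymethoxy)phenyl N,N-diethylcarbamate F5. An I2 quench at −78 °C, before any anionic Fries shift, gives 2-iodo-4-methoxy-3,5-bis(methoxymethoxy)phenyl N,N-diethylcarbamate F6. NaOH (EtOH–H2O, reflux) cleaves the carbamate to 5.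

**Step 4.** Double exchange, protonation of 7 or incomplete borate capture would give mixtures that are hard to separate.

The fallback sets out from 6 and comes back at 9. It is a copper-catalysed Ullmann-type hydroxylation (CuI 10 mol %, 8-hydroxyquinoline 20 mol %, KOH, DMSO–H2O, 100 °C, 6 in 1.5-fold excess, then acidification). The first-formed phenoxide is so electron-rich that its remaining C–I bond reacts much more slowly, and surplus 6 is recovered. New compounds on this way: none F0.

## Further compounds

F1 | step 7 | 2-hydroxy-5-methoxy-4,6-bis(methoxymethoxy)benzaldehyde | COCOc1cc(O)c(C=O)c(OCOC)c1OC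
F2 | step 7 | lithium [2,5-dimethoxy-4-(methoxymethoxy)phenyl]acetylide | [Li]C#Cc1cc(OC)c(OCOC)cc1OC
F3 | step 7 | racemic 3-[2,5-dimethoxy-4-(methoxymethoxy)phenyl]-1-[2-hydroxy-5-methoxy-4,6-bis(methoxymethoxy)phenyl]prop-2-yn-1-ol | COCOc1cc(O)c(C(O)C#Cc2cc(OC)c(OCOC)cc2OC)c(OCOC)c1OC
F4 | step 3 | 4-methoxy-3,5-bis(methoxymethoxy)phenyl N,N-diethylcarbamate | CCN(CC)C(=O)Oc1cc(OCOC)c(OC)c(OCOC)c1
F5 | step 3 | 2-lithio-4-methoxy-3,5-bis(methoxymethoxy)phenyl N,N-diethylcarbamate | CCN(CC)C(=O)Oc1cc(OCOC)c(OC)c(OCOC)c1[Li]
F6 | step 3 | 2-iodo-4-methoxy-3,5-bis(methoxymethoxy)phenyl N,N-diethylcarbamate | CCN(CC)C(=O)Oc1cc(OCOC)c(OC)c(OCOC)c1I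
F0 | step 4 | none | none
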